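The readings come from a simulation with made-up constants; noise was put on by code.

4 questions stand below, and one quantity answers them.

| flask | starting material | second substrate | free enzyme | remark | time |
|---|---|---|---|---|---|
| autumn | 0.10 M | 0.50 equiv | 0.01 mol% | run made earlier |  |
| noon | 0.050 M | 0.50 equiv | 0.01 mol% | run made earlier |  |
| midnight | 0.075 M | 0.50 equiv | 0.01 mol% | run made earlier |  |
| dusk | 0.10 M | 0.50 equiv | 0.015 mol% | run made earlier |  |
| gamma | 0.10 M | 0.500 equiv (fed, over 40 h) | 0.01 mol% | all else is in the flask from the start; the feed brings no volume worth counting | 2.5 d |
| eta | 0.10 M (fed, over 40 h) | 0.500 equiv | 0.01 mol% | all else is in the flask from the start; the feed brings no volume worth counting | 2.5 d |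
| delta | 0.10 M | 0.500 equiv | 0.01 mol% | everything together at the start | 2.5 d |

- autumn (time / h: target / %): 3.00: 4.2; 6.00: 8.0; 15.0: 17.6; 40.0: 30.7
- noon (time / d: target / %): 0.208: 4.7; 0.500: 12.0; 1.04: 20.1; 2.50: 34.0
- midnight (time / d: target / %): 0.208: 5.7; 0.500: 13.6; 1.04: 23.5; 2.50: 32.2
- dusk (time / d: target / %): 0.333: 14.6; 0.833: 30.5; 1.67: 31.9; 2.50: 32.9

(scatter of a reading: 0.5 percentage points)

- which flask leads in amount of target, in percent of the starting material charged ("all alike" within 1.5 percentage points) (gamma / eta / delta / all alike)
- how much target is there at the end, in percent of the starting material charged: gamma
- how much target is there at the end, in percent of the starting material charged: eta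
- how much target is there at the end, in percent of the starting material charged: delta

- steps thought possible: starting material + free enzyme <-> first complex; second complex -> free enzyme + target; second substrate + loaded enzyme <-> second complex; second substrate + free enzyme + target -> free enzyme + over-reaction product; first complex <-> loaded enzyme + first product; starting material + second substrate -> uncatalysed product

1. Reckon with what is lost, not what is made. One second substrate gives at best one target, so with second substrate as the limiting reagent your ceiling is 50.0 % of the starting material charged. The dusk run reads 32.9 % at its last point, so 34.2 % of its second substrate does not stand as target there. Call this λ, the lost fraction: the share of the second substrate charged that does not stand as target at the end.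

2. First extreme: suppose λ stays at that dusk reading. Target is then 32.9 %. This is my figure for delta and for eta, where the second substrate starts in full.

3. Second extreme: suppose each drop of second substrate meets enzyme at once. Then λ is zero and target reaches the ceiling.

4. Flask gamma lies between. Up to 15.0 h its feed delivers 18.8 %, while the autumn run made 17.6 %, so over those hours the pace of the autumn run stands near that of the feed. As a judgement I place gamma midway and commit to half the dusk λ, which gives 41.4 %.

5. The forecast names gamma as leader, with 42 % there, 31 % in eta and 32 % in delta, a little apart from my figures. Its ground for gamma is that “side losses shrink”.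

6. The flasks give 38.8 % in gamma, 28.1 % in eta and 29.7 % in delta, so gamma leads.

    starting material + free enzyme ⇌ first complex (K = 11.0 /M, k = 76.0 /M/s)
    second complex → free enzyme + target (k = 1.80 /s)
    second substrate + loaded enzyme ⇌ second complex (K = 15.0 /M, k = 49.0 /M/s)
    second substrate + free enzyme + target → free enzyme + over-reaction product (k = 31.0 /M²/s)
    first complex ⇌ loaded enzyme + first product (K = 0.0930 M, k = 0.0900 /s)
    starting material + second substrate → uncatalysed product (k = 7.90 × 10⁻⁵ /M/s)

With 0.13 % of second substrate left in gamma and 0.047 % in eta, gamma's λ is 22.5 %, less than eta's 43.7 %. The largest single effect on that gap among the steps tried is the way back from first complex to starting material and free enzyme: in the run without it, the difference in target between gamma and eta falls from 11 percentage points to 0.61 points. In the flask like eta but charged with 0.300 equiv of second substrate, target is 21.3 % and λ is 29.0 %.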